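The isocoumarin lactone ring (O2, C1, C8a, C4a, C4, C3) is 6‑pentylpyran‑2‑one itself, and the C8a–C4a bond of ring A is that pyranone's weakly aromatic C3=C4 bond. The route exploits this: the remaining benzo carbons C8, C7, C6 and C5 (oxygen on C8 and C6) are attached to pyranone C3 as an (E)‑1‑aryloxy‑3‑silyloxybuta‑1,3‑dienyl chain, with benzyl‑protected ring B already on the ether oxygen. One operation, a thermal six‑electron electrocyclisation (C5–C4a bond) followed by DDQ dehydrogenation, then completes ring A. The diaryl ether arises earlier by oxa‑Michael addition of the ring B phenol to a pyranonyl ynone.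

Key step: step 9

Remark: ring B is numbered as a benzoate (carboxyl carbon on C1) and the bicycle as 1H‑isochromen‑1‑one.
Remark: olivetolic acid 7 is taken as purchased, which avoids a regiochemically uncertain carboxylation of olivetol; racemic 4 is used because its carbinol centre is oxidised away in step 3.
Remark: the E enone 13 (aryloxy oxygen anti to the acetyl group) is assumed to be the more stable geometric isomer, as for β‑alkoxy enones, so step 7 is run under equilibrating conditions.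

Step 1
Reactants: 1 6‑pentylpyran‑2‑one
Product: 3 3‑bromo‑6‑pentylpyran‑2‑one, via trans‑3,4‑dibromo‑6‑pentyl‑3,4‑dihydropyran‑2‑one 2 (not isolated)
Conditions: Br2 (1.05 equiv), CH2Cl2, 0 °C to rt, dark; then Et3N, 0 °C
Reagents that add atoms: bromine, BrBr
Why: Electrophilic bromination by addition–elimination, in which bromine attacks C3, the terminus of the cyclic dienyl ester O1–C6=C5–C4=C3, as in 2‑pyranone itself and in coumarin, and triethylamine removes HBr from the 3,4‑dibromide by E1cB elimination to restore the pyranone.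

Step 2
Reactants: 3 3‑bromo‑6‑pentylpyran‑2‑one; 4 but‑3‑yn‑2‑ol (racemic)
Product: 5 3‑(3‑hydroxybut‑1‑yn‑1‑yl)‑6‑pentylpyran‑2‑one (racemic)
Conditions: Pd(PPh3)2Cl2 (3 mol%), CuI (6 mol%), Et3N, THF, rt
Reagents that add atoms: none
Why: Sonogashira coupling at the C3–Br bond of a 2‑pyranone, an electron‑poor vinylic bromide that should undergo oxidative addition readily, with a tertiary amine base that does not open the lactone.

Step 3
Reactants: 5 3‑(3‑hydroxybut‑1‑yn‑1‑yl)‑6‑pentylpyran‑2‑one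
Product: 6 4‑(2‑oxo‑6‑pentylpyran‑3‑yl)but‑3‑yn‑2‑one
Conditions: Dess–Martin periodinane, CH2Cl2, 0 °C to rt
Reagents that add atoms: none
Why: Dess–Martin oxidation of a secondary propargylic alcohol to the ynone under near‑neutral conditions that leave the pyranone and the base‑sensitive ynone untouched.

Step 4
Reactants: 7 olivetolic acid (2,4‑dihydroxy‑6‑pentylbenzoic acid)
Product: 8 benzyl 2,4‑bis(benzyloxy)‑6‑pentylbenzoate
Conditions: BnBr (3.5 equiv), K2CO3, DMF, rt to 60 °C
Reagents that add atoms: benzyl bromide, BrCc1ccccc1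
Why: Williamson alkylation of the carboxylate and both phenoxides, the carboxylate reacting first so that the acid is masked as its ester before warming could decarboxylate it.

Step 5
Reactants: 8 benzyl 2,4‑bis(benzyloxy)‑6‑pentylbenzoate
Product: 9 benzyl 2,4‑bis(benzyloxy)‑5‑iodo‑6‑pentylbenzoate
Conditions: N‑iodosuccinimide (1.1 equiv), CF3CO2H (0.3 equiv), MeCN, 0 °C to rt
Reagents that add atoms: N‑iodosuccinimide, O=C1CCC(=O)N1I
Why: Electrophilic aromatic iodination at C5, which is para to the 2‑benzyloxy group, ortho to the 4‑benzyloxy group and meta to the ester, in preference to C3 between the two ethers, the selectivity shown by 3,5‑dialkoxytoluenes and orsellinate ethers.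

Step 6
Reactants: 9 benzyl 2,4‑bis(benzyloxy)‑5‑iodo‑6‑pentylbenzoate
Product: 12 benzyl 2,4‑bis(benzyloxy)‑5‑hydroxy‑6‑pentylbenzoate, via arylmagnesium chloride 10 (not isolated), via dimethyl arylboronate 11 (not isolated)
Conditions: iPrMgCl·LiCl, THF, −20 °C; B(OMe)3, −20 °C to rt; then AcOH, 30% H2O2, 0 °C
Reagents that add atoms: hydrogen peroxide, OO
Why: Iodine–magnesium exchange, assisted by the flanking benzyloxy group and tolerated at low temperature by the doubly ortho‑substituted benzyl ester, followed by borylation and boronate oxidation with 1,2‑migration of the aryl group from boron to oxygen.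

Step 7
Reactants: 12 benzyl 2,4‑bis(benzyloxy)‑5‑hydroxy‑6‑pentylbenzoate; 6 4‑(2‑oxo‑6‑pentylpyran‑3‑yl)but‑3‑yn‑2‑one
Product: 13 benzyl 2,4‑bis(benzyloxy)‑5‑{[(1E)‑3‑oxo‑1‑(2‑oxo‑6‑pentylpyran‑3‑yl)but‑1‑en‑1‑yl]oxy}‑6‑pentylbenzoate
Conditions: Cs2CO3 (0.2 equiv), MeCN, rt to 40 °C, until the E/Z ratio is constant
Reagents that add atoms: none
Why: Oxa‑Michael addition of the phenoxide to the ynone carbon that bears the pyranone, after which reversible phenoxide addition–elimination on the push‑pull enone should equilibrate the alkene to the E isomer.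

Step 8
Reactants: 13 benzyl 2,4‑bis(benzyloxy)‑5‑{[(1E)‑3‑oxo‑1‑(2‑oxo‑6‑pentylpyran‑3‑yl)but‑1‑en‑1‑yl]oxy}‑6‑pentylbenzoate
Product: 14 benzyl 2,4‑bis(benzyloxy)‑5‑{[(1E)‑3‑(tert‑butyldimethylsilyloxy)‑1‑(2‑oxo‑6‑pentylpyran‑3‑yl)buta‑1,3‑dien‑1‑yl]oxy}‑6‑pentylbenzoate
Conditions: TBSOTf (1.2 equiv), Et3N, CH2Cl2, −78 to 0 °C; filtration through Et3N‑deactivated silica
Reagents that add atoms: tert‑butyldimethylsilyl trifluoromethanesulfonate, CC(C)(C)[Si](C)(C)OS(=O)(=O)C(F)(F)F
Why: Soft enolisation of the methyl ketone, the only enolisable position, should give the cross‑conjugated silyl dienol ether in the way 1‑alkoxy‑3‑silyloxybutadienes are made from β‑alkoxy enones, at a temperature low enough to keep the alkene geometry.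

Step 9
Reactants: 14 benzyl 2,4‑bis(benzyloxy)‑5‑{[(1E)‑3‑(tert‑butyldimethylsilyloxy)‑1‑(2‑oxo‑6‑pentylpyran‑3‑yl)buta‑1,3‑dien‑1‑yl]oxy}‑6‑pentylbenzoate
Product: 16 benzyl 2,4‑bis(benzyloxy)‑5‑{[6‑(tert‑butyldimethylsilyloxy)‑1‑oxo‑3‑pentyl‑1H‑isochromen‑8‑yl]oxy}‑6‑pentylbenzoate, via 4a,5‑dihydroisocoumarin 15 (not isolated)
Conditions: degassed PhMe (0.01 M), sealed tube, 140 °C; then DDQ (1.1 equiv), rt
Reagents that add atoms: none
Why: Proposed new method: the pyranone C3=C4 bond (C8a=C4a), the E aryloxy alkene (C8=C7) and the silyl enol ether (C6=C5) make up a cis‑hexatriene that should close on heating by a concerted six‑electron electrocyclisation between the enol ether CH2 (C5) and pyranone C4 (C4a) to the 4a,5‑dihydro compound 15, from which DDQ takes a hydride at C5 and a proton at C4a so that ring A becomes benzenoid and the pyranone is restored. The closest known reaction type is the thermal electrocyclisation and oxidative aromatisation of 2‑silyloxyhexatrienes used to benzannulate vinyl‑substituted heteroarenes; a 2‑pyranone C3=C4 bond has not served as the triene terminus, but it is only weakly aromatic and the triene carries an acceptor (the lactone carbonyl on C8a) next to a donor (the aryloxy group on C8), a captodative pattern that lowers the barrier of hexatriene closure. Ring A is the only ring closed, as a six‑membered carbocycle in the thermally allowed disrotatory mode. The one new stereocentre, C4a of 15, forms racemic and is destroyed by the dehydrogenation, so no stereocontrol is required. The step needs the E geometry of the C8=C7 alkene, fixed in step 7 and carried through step 8, so that the diene terminus can reach C4, and it needs unimolecular closure to outrun bimolecular cycloaddition of the pyranone, which high dilution secures; regiochemistry is not in doubt because C4 is the only pyranone carbon within reach of C5.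

Step 10
Reactants: 16 benzyl 2,4‑bis(benzyloxy)‑5‑{[6‑(tert‑butyldimethylsilyloxy)‑1‑oxo‑3‑pentyl‑1H‑isochromen‑8‑yl]oxy}‑6‑pentylbenzoate
Product: 17 benzyl 2,4‑bis(benzyloxy)‑5‑[(6‑hydroxy‑1‑oxo‑3‑pentyl‑1H‑isochromen‑8‑yl)oxy]‑6‑pentylbenzoate
Conditions: Bu4NF, AcOH, THF, 0 °C
Reagents that add atoms: none
Why: Fluoride‑induced cleavage of the aryl silyl ether, fast for a phenol para to the lactone carbonyl, with acetic acid buffering the phenoxide so that the lactone and the benzyl ester are not attacked.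

Step 11
Reactants: 17 benzyl 2,4‑bis(benzyloxy)‑5‑[(6‑hydroxy‑1‑oxo‑3‑pentyl‑1H‑isochromen‑8‑yl)oxy]‑6‑pentylbenzoate
Product: 18 2,4‑dihydroxy‑5‑[(6‑hydroxy‑1‑oxo‑3‑pentyl‑1H‑isochromen‑8‑yl)oxy]‑6‑pentylbenzoic acid (CNP0439913.0)
Conditions: H2 (1 atm), 10% Pd/C, EtOAc, rt
Reagents that add atoms: none
Why: Hydrogenolysis of the two benzyl ethers and the benzyl ester should be faster than saturation of the trisubstituted enol‑lactone alkene, and it frees the acid under neutral conditions that do not decarboxylate the β‑resorcylic acid.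

Compound list
1 | 6‑pentylpyran‑2‑one | CCCCCc1cccc(=O)o1 | starting material
2 | trans‑3,4‑dibromo‑6‑pentyl‑3,4‑dihydropyran‑2‑one (racemic, one enantiomer drawn; formed in the flask in step 1) | CCCCCC1=C[C@H](Br)[C@@H](Br)C(=O)O1 | intermediate
3 | 3‑bromo‑6‑pentylpyran‑2‑one | CCCCCc1ccc(Br)c(=O)o1 | intermediate
4 | but‑3‑yn‑2‑ol (racemic) | CC(O)C#C | starting material
5 | 3‑(3‑hydroxybut‑1‑yn‑1‑yl)‑6‑pentylpyran‑2‑one (racemic) | CCCCCc1ccc(C#CC(C)O)c(=O)o1 | intermediate
6 | 4‑(2‑oxo‑6‑pentylpyran‑3‑yl)but‑3‑yn‑2‑one | CCCCCc1ccc(C#CC(C)=O)c(=O)o1 | intermediate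
7 | olivetolic acid (2,4‑dihydroxy‑6‑pentylbenzoic acid) | CCCCCc1cc(O)cc(O)c1C(=O)O | starting material
8 | benzyl 2,4‑bis(benzyloxy)‑6‑pentylbenzoate | CCCCCc1cc(OCc2ccccc2)cc(OCc2ccccc2)c1C(=O)OCc1ccccc1 | intermediate
9 | benzyl 2,4‑bis(benzyloxy)‑5‑iodo‑6‑pentylbenzoate | CCCCCc1c(I)c(OCc2ccccc2)cc(OCc2ccccc2)c1C(=O)OCc1ccccc1 | intermediate
10 | [2,4‑bis(benzyloxy)‑3‑(benzyloxycarbonyl)... ]arylmagnesium chloride: benzyl 2,4‑bis(benzyloxy)‑5‑(chloromagnesio)‑6‑pentylbenzoate (formed in the flask in step 6) | CCCCCc1c([Mg]Cl)c(OCc2ccccc2)cc(OCc2ccccc2)c1C(=O)OCc1ccccc1 | intermediate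
11 | benzyl 2,4‑bis(benzyloxy)‑5‑(dimethoxyboryl)‑6‑pentylbenzoate (formed in the flask in step 6) | CCCCCc1c(B(OC)OC)c(OCc2ccccc2)cc(OCc2ccccc2)c1C(=O)OCc1ccccc1 | intermediate
12 | benzyl 2,4‑bis(benzyloxy)‑5‑hydroxy‑6‑pentylbenzoate | CCCCCc1c(O)c(OCc2ccccc2)cc(OCc2ccccc2)c1C(=O)OCc1ccccc1 | intermediate
13 | benzyl 2,4‑bis(benzyloxy)‑5‑{[(1E)‑3‑oxo‑1‑(2‑oxo‑6‑pentylpyran‑3‑yl)but‑1‑en‑1‑yl]oxy}‑6‑pentylbenzoate | CCCCCc1ccc(/C(Oc2c(OCc3ccccc3)cc(OCc3ccccc3)c(C(=O)OCc3ccccc3)c2CCCCC)=C\C(C)=O)c(=O)o1 | intermediate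
14 | benzyl 2,4‑bis(benzyloxy)‑5‑{[(1E)‑3‑(tert‑butyldimethylsilyloxy)‑1‑(2‑oxo‑6‑pentylpyran‑3‑yl)buta‑1,3‑dien‑1‑yl]oxy}‑6‑pentylbenzoate | CCCCCc1ccc(/C(Oc2c(OCc3ccccc3)cc(OCc3ccccc3)c(C(=O)OCc3ccccc3)c2CCCCC)=C\C(=C)O[Si](C)(C)C(C)(C)C)c(=O)o1 | intermediate
15 | benzyl 2,4‑bis(benzyloxy)‑5‑{[6‑(tert‑butyldimethylsilyloxy)‑1‑oxo‑3‑pentyl‑4a,5‑dihydro‑1H‑isochromen‑8‑yl]oxy}‑6‑pentylbenzoate (racemic at C4a; formed in the flask in step 9) | CCCCCC1=CC2CC(O[Si](C)(C)C(C)(C)C)=CC(Oc3c(OCc4ccccc4)cc(OCc4ccccc4)c(C(=O)OCc4ccccc4)c3CCCCC)=C2C(=O)O1 | intermediate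
16 | benzyl 2,4‑bis(benzyloxy)‑5‑{[6‑(tert‑butyldimethylsilyloxy)‑1‑oxo‑3‑pentyl‑1H‑isochromen‑8‑yl]oxy}‑6‑pentylbenzoate | CCCCCc1cc2cc(O[Si](C)(C)C(C)(C)C)cc(Oc3c(OCc4ccccc4)cc(OCc4ccccc4)c(C(=O)OCc4ccccc4)c3CCCCC)c2c(=O)o1 | intermediate
17 | benzyl 2,4‑bis(benzyloxy)‑5‑[(6‑hydroxy‑1‑oxo‑3‑pentyl‑1H‑isochromen‑8‑yl)oxy]‑6‑pentylbenzoate | CCCCCc1cc2cc(O)cc(Oc3c(OCc4ccccc4)cc(OCc4ccccc4)c(C(=O)OCc4ccccc4)c3CCCCC)c2c(=O)o1 | intermediate
18 | 2,4‑dihydroxy‑5‑[(6‑hydroxy‑1‑oxo‑3‑pentyl‑1H‑isochromen‑8‑yl)oxy]‑6‑pentylbenzoic acid | CCCCCc1cc2cc(O)cc(Oc3c(O)cc(O)c(C(=O)O)c3CCCCC)c2c(=O)o1 | target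

Total step count: 11. Longest linear sequence: 8 steps (7 to 18 through steps 4–11; equally 1 to 18 through steps 1–3 and 7–11).

Steps most likely to fail

1. Step 9 (Proposed new method). The pyranone C3=C4 bond may not enter the closure below the temperature at which the silyl dienol ether degrades. Bimolecular cycloaddition of the pyranone diene may compete, and the dihydro intermediate may lose its aryloxy or silyloxy group by elimination before it is dehydrogenated. A change of conditions (Me2AlCl on the lactone carbonyl at low temperature) would be tried first. The fallback uses known chemistry only, sets out from iodide 9 and returns to the route at target 18; ring A is made separately as an isocoumarin and joined to ring B by copper‑catalysed diaryl ether formation. Lateral lithiation of purchased methyl 2,4‑dimethoxy‑6‑methylbenzoate (LiN(iPr)2, THF, −78 °C) and acylation with N‑methoxy‑N‑methylhexanamide should give methyl 2,4‑dimethoxy‑6‑(2‑oxoheptyl)benzoate F1. Enol‑lactonisation (TsOH, PhMe, reflux) then gives 6,8‑dimethoxy‑3‑pentylisocoumarin F2, and BBr3 (CH2Cl2, −78 °C to rt) gives 6,8‑dihydroxy‑3‑pentylisocoumarin F3. Its 6‑hydroxyl is benzylated selectively (BnBr, K2CO3, acetone; the 8‑hydroxyl is hydrogen bonded to the lactone carbonyl) to give 6‑(benzyloxy)‑8‑hydroxy‑3‑pentylisocoumarin F4. Ullmann coupling of F4 with 9 (CuI, picolinic acid, K3PO4, DMSO, 90 °C) should give benzyl 2,4‑bis(benzyloxy)‑5‑{[6‑(benzyloxy)‑1‑oxo‑3‑pentyl‑1H‑isochromen‑8‑yl]oxy}‑6‑pentylbenzoate F5, and hydrogenolysis under the conditions of step 11 gives 18.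

2. Step 7. Kinetic anti addition may leave the aryloxy group cis to the acetyl group, and the doubly flanked phenoxide may add so slowly that the ynone oligomerises under base. The fallback sets out from ynone 6 and returns at enone 13, replacing direct addition to the alkyne by vinylic substitution. Anti hydrochlorination of 6 (LiCl, AcOH, MeCN, rt to 60 °C) should give the storable (Z)‑4‑chloro‑4‑(2‑oxo‑6‑pentylpyran‑3‑yl)but‑3‑en‑2‑one F6. Addition–elimination with the caesium phenoxide of 12 (Cs2CO3, DMF, rt to 50 °C) then gives 13. The enolate intermediate can rotate before chloride leaves, and excess phenoxide keeps the product under thermodynamic control; catalytic iodine in CH2Cl2 is available to complete the equilibration.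

3. Step 6. Exchange at an iodide flanked by a benzyloxy and a pentyl group may be slow, so that the Grignard reagent is protonated (loss of iodine without oxygenation) or attacks the benzyl ester. The fallback sets out from iodide 9 and returns at phenol 12 without any organomagnesium species. Miyaura borylation (Pd(OAc)2, SPhos, B2pin2, KOAc, dioxane, 90 °C) should give benzyl 2,4‑bis(benzyloxy)‑6‑pentyl‑5‑(4,4,5,5‑tetramethyl‑1,3,2‑dioxaborolan‑2‑yl)benzoate F7, which NaBO3·4H2O (THF/H2O, rt) oxidises to 12.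

Further compounds
F1 | step 9 | methyl 2,4‑dimethoxy‑6‑(2‑oxoheptyl)benzoate | CCCCCC(=O)Cc1cc(OC)cc(OC)c1C(=O)OC
F2 | step 9 | 6,8‑dimethoxy‑3‑pentylisocoumarin | CCCCCc1cc2cc(OC)cc(OC)c2c(=O)o1
F3 | step 9 | 6,8‑dihydroxy‑3‑pentylisocoumarin | CCCCCc1cc2cc(O)cc(O)c2c(=O)o1
F4 | step 9 | 6‑(benzyloxy)‑8‑hydroxy‑3‑pentylisocoumarin | CCCCCc1cc2cc(OCc3ccccc3)cc(O)c2c(=O)o1
F5 | step 9 | benzyl 2,4‑bis(benzyloxy)‑5‑{[6‑(benzyloxy)‑1‑oxo‑3‑pentyl‑1H‑isochromen‑8‑yl]oxy}‑6‑pentylbenzoate | CCCCCc1cc2cc(OCc3ccccc3)cc(Oc3c(OCc4ccccc4)cc(OCc4ccccc4)c(C(=O)OCc4ccccc4)c3CCCCC)c2c(=O)o1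
F6 | step 7 | (Z)‑4‑chloro‑4‑(2‑oxo‑6‑pentylpyran‑3‑yl)but‑3‑en‑2‑one | CCCCCc1ccc(/C(Cl)=C/C(C)=O)c(=O)o1
F7 | step 6 | benzyl 2,4‑bis(benzyloxy)‑6‑pentyl‑5‑(4,4,5,5‑tetramethyl‑1,3,2‑dioxaborolan‑2‑yl)benzoate | CCCCCc1c(B2OC(C)(C)C(C)(C)O2)c(OCc2ccccc2)cc(OCc2ccccc2)c1C(=O)OCc1ccccc1
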